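## Retrosynthetic overview

1. The C3–O ester bond is cut last: a core alcohol carrying C9–OSiEt3 plus (2E,5R)-5-(angeloyloxy)hex-2-enoic acid, itself made from (R)-pent-4-en-2-ol, angelic acid and acrylic acid by esterification and cross-metathesis.
2. The C7 isopropenyl group comes from acetone aldol addition and dehydration on the cis-decalone, where the target's C7 configuration is the sterically and thermodynamically preferred one.
3. Key C–O bond: C9–O, formed together with C10–H from the 9(10)-en-8-one by a one-pot copper hydride-catalysed reductive α-silyloxylation (new), which delivers the C9 oxygen already protected.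
4. Ring B (second ring): methyl cuprate addition and α-silyl vinyl ketone annulation on (R)-4-(PMB-oxy)-2-methylcyclohex-2-enone, setting C4 and C5.
5. Ring A (first ring): organocatalytic Michael addition of PMB-oxyacetaldehyde to ethyl vinyl ketone, then aldol condensation, setting C3.

Assumption: the named starting materials are catalogue chemicals. Decalin carbons carry eremophilane numbers (C3 ester carbinol, C4 and C5 methyl-bearing, C7 isopropenyl-bearing, C8 ketone, C9 carbinol, C10 ring-fusion CH); PMB = 4-methoxybenzyl, IPr = 1,3-bis(2,6-diisopropylphenyl)imidazol-2-ylidene.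

## Route

Step 1
Reactants: 1 [(4-methoxybenzyl)oxy]acetaldehyde; 2 ethyl vinyl ketone (pent-1-en-3-one)
Product: 4 (4R)-4-[(4-methoxybenzyl)oxy]-2-methylcyclohex-2-en-1-one, via keto-aldehyde 3 (not isolated)
Conditions: (S)-2-[methoxy(diphenyl)methyl]pyrrolidine (5 mol%), ethyl 3,4-dihydroxybenzoate (20 mol%), neat, 4 °C; then 0.1 M aq KOH, nBu4NOH (cat.), Et2O/THF, 0 °C → rt
Reagents that add atoms: none
Why: Enamine-catalysed asymmetric Michael addition of the aldehyde to the vinyl ketone (the (S)-prolinol ether shields one face of the E-enamine, so C–C bond formation on its Re face sets the 2R oxygen-bearing centre, the future C3), followed by intramolecular aldol condensation (Robinson-type annulation) that closes ring A without touching that centre.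

Step 2
Reactants: 4 (4R)-4-[(4-methoxybenzyl)oxy]-2-methylcyclohex-2-en-1-one; 5 3-(trimethylsilyl)but-3-en-2-one
Product: 8 (4aR,5R,6R)-6-[(4-methoxybenzyl)oxy]-4a,5-dimethyl-4,4a,5,6,7,8-hexahydronaphthalen-2(3H)-one, via lithium enolate 6 (not isolated), via silyl diketone 7 (not isolated)
Conditions: Me2CuLi (1.5 equiv, from MeLi and CuBr·SMe2), Et2O, −78 → −20 °C; then 5 (1.3 equiv), −78 → −20 °C; then KOH, MeOH, 0 → 60 °C
Reagents that add atoms: lithium dimethylcuprate, Me2CuLi, [Li+].C[Cu-]C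
Why: The cuprate adds to the enone β-carbon anti to the neighbouring PMB-oxy group (sets C4), the enolate is alkylated by the α-silyl vinyl ketone anti to the new methyl (sets quaternary C5 with the two methyls cis), and methanolic KOH removes silicon and closes ring B by aldol condensation (conjugate addition–Michael–Robinson annulation).

Step 3
Reactants: 8 (4aR,5R,6R)-6-[(4-methoxybenzyl)oxy]-4a,5-dimethyl-4,4a,5,6,7,8-hexahydronaphthalen-2(3H)-one
Product: 9 (1R,4aR,5R,6R,8aS)-6-[(4-methoxybenzyl)oxy]-4a,5-dimethyl-1-[(triethylsilyl)oxy]octahydronaphthalen-2(1H)-one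
Conditions: (IPr)CuCl (5 mol%), NaOtBu (6 mol%), Et3SiOOSiEt3 (1.5 equiv), (EtO)2MeSiH (1.3 equiv, added over 4 h), toluene, −20 → 0 °C
Reagents that add atoms: bis(triethylsilyl) peroxide, CC[Si](CC)(CC)OO[Si](CC)(CC)CC
Why: Proposed new method: copper hydride-catalysed reductive α-silyloxylation of an enone — (IPr)CuH, formed from (IPr)CuOtBu and the hydrosilane, transfers hydride to C10 on the face syn to the angular methyl (as known copper hydride and cuprate additions to 4a-methyl octalones do), giving a cis-fused catalyst-bound copper enolate whose C9 attacks the O–O bond of the bis(silyl) peroxide from the convex face (silyloxy equatorial, cis to H-10), forming the C9–O bond and (IPr)CuOSiEt3, which the hydrosilane returns to (IPr)CuH by σ-bond metathesis; the closest known reactions are copper hydride-catalysed reductive aldol and hydroamination (enolate or alkylcopper trapped by an electrophile with silane turnover), enolate hydroxylation by bis(trimethylsilyl) peroxide, manganese hydride/O2 reductive α-hydroxylation of enones, and the two-step conjugate reduction/Rubottom oxidation.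

Step 4
Reactants: 9 (1R,4aR,5R,6R,8aS)-6-[(4-methoxybenzyl)oxy]-4a,5-dimethyl-1-[(triethylsilyl)oxy]octahydronaphthalen-2(1H)-one
Product: 11 (1R,3R,4aR,5R,6R,8aS)-3-(2-hydroxypropan-2-yl)-6-[(4-methoxybenzyl)oxy]-4a,5-dimethyl-1-[(triethylsilyl)oxy]octahydronaphthalen-2(1H)-one, via lithium enolate 10 (not isolated)
Conditions: LiN(iPr)2 (1.15 equiv), THF, −78 °C; then acetone (3 equiv), −78 °C; AcOH quench at −78 °C
Reagents that add atoms: acetone, CC(C)=O
Why: Kinetic deprotonation takes the C7 methylene rather than the hindered silyloxy-bearing C9 methine, and the lithium enolate adds to acetone (directed aldol addition) on the face away from the axial C5–C4 bond, placing the new group equatorial at C7, which is also the thermodynamically preferred configuration.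

Step 5
Reactants: 11 (1R,3R,4aR,5R,6R,8aS)-3-(2-hydroxypropan-2-yl)-6-[(4-methoxybenzyl)oxy]-4a,5-dimethyl-1-[(triethylsilyl)oxy]octahydronaphthalen-2(1H)-one
Product: 12 (1R,3R,4aR,5R,6R,8aS)-6-[(4-methoxybenzyl)oxy]-4a,5-dimethyl-3-(prop-1-en-2-yl)-1-[(triethylsilyl)oxy]octahydronaphthalen-2(1H)-one
Conditions: SOCl2 (2 equiv), pyridine, −20 → 0 °C
Reagents that add atoms: none
Why: Dehydration through the tertiary chlorosulfite (E2 elimination) takes one of the six freely accessible methyl hydrogens in preference to the hindered ring C7–H, giving the isopropenyl group and leaving C7 untouched.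

Step 6
Reactants: 12 (1R,3R,4aR,5R,6R,8aS)-6-[(4-methoxybenzyl)oxy]-4a,5-dimethyl-3-(prop-1-en-2-yl)-1-[(triethylsilyl)oxy]octahydronaphthalen-2(1H)-one
Product: 13 (1R,3R,4aR,5R,6R,8aS)-6-hydroxy-4a,5-dimethyl-3-(prop-1-en-2-yl)-1-[(triethylsilyl)oxy]octahydronaphthalen-2(1H)-one
Conditions: DDQ (1.3 equiv), CH2Cl2/pH 7 phosphate buffer (10:1), 0 °C
Reagents that add atoms: none
Why: Oxidative PMB ether cleavage: DDQ oxidises the electron-rich benzyl ether to an oxocarbenium ion that water hydrolyses, leaving the silyl ether, the ketone and the 1,1-disubstituted alkene intact.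

Step 7
Reactants: 14 angelic acid, (2Z)-2-methylbut-2-enoic acid; 15 (2R)-pent-4-en-2-ol
Product: 17 (2R)-pent-4-en-2-yl (2Z)-2-methylbut-2-enoate, via mixed anhydride 16 (not isolated)
Conditions: 2,4,6-Cl3C6H2COCl, Et3N, toluene, rt; then 15, toluene, 80 °C
Reagents that add atoms: none
Why: Yamaguchi esterification through the mixed anhydride without a nucleophilic catalyst acylates the alcohol while keeping the Z (angelate) geometry, and the carbinol centre is not touched.

Step 8
Reactants: 17 (2R)-pent-4-en-2-yl (2Z)-2-methylbut-2-enoate; 18 acrylic acid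
Product: 19 (2E,5R)-5-{[(2Z)-2-methylbut-2-enoyl]oxy}hex-2-enoic acid
Conditions: second-generation Hoveyda–Grubbs catalyst RuCl2(H2IMes)(=CH-C6H4-2-OiPr) (3 mol%), acrylic acid (3 equiv), CH2Cl2, 40 °C
Reagents that add atoms: none
Why: Olefin cross-metathesis of the terminal alkene and acrylic acid gives the E-enoic acid under thermodynamic control, the trisubstituted electron-poor angelate alkene being inert to the ruthenium carbene.

Step 9
Reactants: 13 (1R,3R,4aR,5R,6R,8aS)-6-hydroxy-4a,5-dimethyl-3-(prop-1-en-2-yl)-1-[(triethylsilyl)oxy]octahydronaphthalen-2(1H)-one; 19 (2E,5R)-5-{[(2Z)-2-methylbut-2-enoyl]oxy}hex-2-enoic acid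
Product: 21 (1R,2R,4aS,5R,7R,8aR)-1,8a-dimethyl-6-oxo-7-(prop-1-en-2-yl)-5-[(triethylsilyl)oxy]decahydronaphthalen-2-yl (2E,5R)-5-{[(2Z)-2-methylbut-2-enoyl]oxy}hex-2-enoate, via mixed anhydride 20 (not isolated)
Conditions: 19 (1.3 equiv), 2,4,6-Cl3C6H2COCl, Et3N, toluene, rt; then 13, DMAP, 0 °C → rt
Reagents that add atoms: none
Why: Yamaguchi esterification: the equatorial C3 hydroxyl attacks the less hindered enoyl carbonyl of the mixed anhydride (DMAP acyl transfer), forming the C3–O ester bond with retention at every stereocentre, the C9 oxygen being silyl-blocked.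

Step 10
Reactants: 21 (1R,2R,4aS,5R,7R,8aR)-1,8a-dimethyl-6-oxo-7-(prop-1-en-2-yl)-5-[(triethylsilyl)oxy]decahydronaphthalen-2-yl (2E,5R)-5-{[(2Z)-2-methylbut-2-enoyl]oxy}hex-2-enoate
Product: 22 (1R,2R,4aS,5R,7R,8aR)-5-hydroxy-1,8a-dimethyl-6-oxo-7-(prop-1-en-2-yl)decahydronaphthalen-2-yl (2E,5R)-5-{[(2Z)-2-methylbut-2-enoyl]oxy}hex-2-enoate
Conditions: HF·pyridine, pyridine, THF, 0 °C
Reagents that add atoms: none
Why: Fluoride-mediated desilylation of the secondary triethylsilyl ether under buffered conditions frees the C9 hydroxyl without isomerising the isopropenyl ketone, the enoate or the angelate.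

## Compound list

1 | [(4-methoxybenzyl)oxy]acetaldehyde | COc1ccc(COCC=O)cc1 | starting material
2 | ethyl vinyl ketone (pent-1-en-3-one) | CCC(=O)C=C | starting material
3 | (2R)-2-[(4-methoxybenzyl)oxy]-5-oxoheptanal | CCC(=O)CC[C@@H](OCc1ccc(OC)cc1)C=O | intermediate (not isolated)
4 | (4R)-4-[(4-methoxybenzyl)oxy]-2-methylcyclohex-2-en-1-one | CC1=C[C@H](OCc2ccc(OC)cc2)CCC1=O | intermediate
5 | 3-(trimethylsilyl)but-3-en-2-one | CC(=O)C(=C)[Si](C)(C)C | starting material
6 | lithium (3R,4R)-4-[(4-methoxybenzyl)oxy]-2,3-dimethylcyclohex-1-en-1-olate (3-methyl trans to 4-OPMB) | COc1ccc(CO[C@@H]2CCC(O[Li])=C(C)[C@H]2C)cc1 | intermediate (not isolated)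
7 | (2R,3R,4R)-4-[(4-methoxybenzyl)oxy]-2,3-dimethyl-2-[3-oxo-2-(trimethylsilyl)butyl]cyclohexan-1-one (silyl-bearing carbon as a mixture) | COc1ccc(CO[C@@H]2CCC(=O)[C@](C)(CC([Si](C)(C)C)C(C)=O)[C@H]2C)cc1 | intermediate (not isolated)
8 | (4aR,5R,6R)-6-[(4-methoxybenzyl)oxy]-4a,5-dimethyl-4,4a,5,6,7,8-hexahydronaphthalen-2(3H)-one (methyls cis, 3-OPMB trans to them) | COc1ccc(CO[C@@H]2CCC3=CC(=O)CC[C@@]3([C@H]2C)C)cc1 | intermediate
9 | (1R,4aR,5R,6R,8aS)-6-[(4-methoxybenzyl)oxy]-4a,5-dimethyl-1-[(triethylsilyl)oxy]octahydronaphthalen-2(1H)-one (cis-fused; 9-OSiEt3, H-10 and both methyls on one face) | C1C[C@@]2(C)[C@H](CC[C@@H](OCc3ccc(OC)cc3)[C@@H]2C)[C@@H](O[Si](CC)(CC)CC)C1=O | intermediate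
10 | lithium enolate of 9 (C7=C8–OLi) | C=1C[C@@]2(C)[C@H](CC[C@@H](OCc3ccc(OC)cc3)[C@@H]2C)[C@@H](O[Si](CC)(CC)CC)C=1O[Li] | intermediate (not isolated)
11 | (1R,3R,4aR,5R,6R,8aS)-3-(2-hydroxypropan-2-yl)-6-[(4-methoxybenzyl)oxy]-4a,5-dimethyl-1-[(triethylsilyl)oxy]octahydronaphthalen-2(1H)-one | CC(C)(O)[C@H]1C[C@@]2(C)[C@H](CC[C@@H](OCc3ccc(OC)cc3)[C@@H]2C)[C@@H](O[Si](CC)(CC)CC)C1=O | intermediate
12 | (1R,3R,4aR,5R,6R,8aS)-6-[(4-methoxybenzyl)oxy]-4a,5-dimethyl-3-(prop-1-en-2-yl)-1-[(triethylsilyl)oxy]octahydronaphthalen-2(1H)-one | C=C(C)[C@H]1C[C@@]2(C)[C@H](CC[C@@H](OCc3ccc(OC)cc3)[C@@H]2C)[C@@H](O[Si](CC)(CC)CC)C1=O | intermediate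
13 | (1R,3R,4aR,5R,6R,8aS)-6-hydroxy-4a,5-dimethyl-3-(prop-1-en-2-yl)-1-[(triethylsilyl)oxy]octahydronaphthalen-2(1H)-one | C=C(C)[C@H]1C[C@@]2(C)[C@H](CC[C@@H](O)[C@@H]2C)[C@@H](O[Si](CC)(CC)CC)C1=O | intermediate
14 | angelic acid, (2Z)-2-methylbut-2-enoic acid | C/C=C(/C)C(=O)O | starting material
15 | (2R)-pent-4-en-2-ol | C[C@@H](O)CC=C | starting material
16 | (2Z)-2-methylbut-2-enoic 2,4,6-trichlorobenzoic anhydride | C/C=C(/C)C(=O)OC(=O)c1c(Cl)cc(Cl)cc1Cl | intermediate (not isolated)
17 | (2R)-pent-4-en-2-yl (2Z)-2-methylbut-2-enoate | C=CC[C@@H](C)OC(=O)/C(C)=C\C | intermediate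
18 | acrylic acid | C=CC(=O)O | starting material
19 | (2E,5R)-5-{[(2Z)-2-methylbut-2-enoyl]oxy}hex-2-enoic acid | OC(=O)/C=C/C[C@@H](C)OC(=O)/C(C)=C\C | intermediate
20 | mixed anhydride of 19 and 2,4,6-trichlorobenzoic acid | O=C(OC(=O)/C=C/C[C@@H](C)OC(=O)/C(C)=C\C)c1c(Cl)cc(Cl)cc1Cl | intermediate (not isolated)
21 | (1R,2R,4aS,5R,7R,8aR)-1,8a-dimethyl-6-oxo-7-(prop-1-en-2-yl)-5-[(triethylsilyl)oxy]decahydronaphthalen-2-yl (2E,5R)-5-{[(2Z)-2-methylbut-2-enoyl]oxy}hex-2-enoate | C=C(C)[C@H]1C[C@@]2(C)[C@H](CC[C@@H](OC(=O)/C=C/C[C@@H](C)OC(=O)/C(C)=C\C)[C@@H]2C)[C@@H](O[Si](CC)(CC)CC)C1=O | intermediate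
22 | (1R,2R,4aS,5R,7R,8aR)-5-hydroxy-1,8a-dimethyl-6-oxo-7-(prop-1-en-2-yl)decahydronaphthalen-2-yl (2E,5R)-5-{[(2Z)-2-methylbut-2-enoyl]oxy}hex-2-enoate, CNP0210874.1 | C=C(C)[C@H]1C[C@@]2(C)[C@H](CC[C@@H](OC(=O)/C=C/C[C@@H](C)OC(=O)/C(C)=C\C)[C@@H]2C)[C@@H](O)C1=O | target

## Step count and risks

Total steps: 10. Longest linear sequence: 8 (steps 1, 2, 3, 4, 5, 6, 9, 10); steps 7 and 8 make the side-chain acid in parallel.

Steps most likely to fail:

1. Step 3 (the new reductive α-silyloxylation). The hydride may be spent on the peroxide, the hydrosilane may silylate the copper enolate before oxygen transfer, or the product ketone may be over-reduced. The fallback uses known chemistry, sets out from 8 and returns at 9. Conjugate reduction of 8 with [(Ph3P)CuH]6 in the presence of Me3SiCl (benzene/THF, rt) gives the cis-fused trimethylsilyl enol ether F1. Rubottom oxidation (mCPBA, NaHCO3, CH2Cl2, −20 °C; then citric acid, MeOH) gives the 9-hydroxy ketone F2, oxygen entering on the convex face. Et3SiCl and imidazole in DMF then give 9.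

2. Step 5 (dehydration regiochemistry). Elimination into the ring would give the conjugated isopropylidene ketone instead of the isopropenyl group. The fallback sets out from 9 and returns at 12, bypassing aldol 11. LiN(iPr)2 then Me3SiCl (THF, −78 °C) gives the C7-ene trimethylsilyl enol ether F3. Palladium-catalysed α-alkenylation of the derived tin enolate with 2-bromopropene (Pd(OAc)2, P(t-Bu)3, Bu3SnF, toluene, 80 °C) forms the C7–isopropenyl bond directly, and C7 settles in the equatorial configuration of 12.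

3. Step 1 (enamine Michael addition with an α-alkoxy aldehyde donor). The donor class is thinly precedented with vinyl ketones, and the oxygen-bearing centre could lose some enantiopurity before ring closure. The fallback sets out from 1 (and 2) and returns at 3. Condensation of 1 with 1-amino-2-(methoxymethyl)pyrrolidine gives the hydrazone F4. Separately, 2 is converted (Me3SiCl, NaI, MeCN; then ethylene glycol) to the iodo ketal F5. Azaenolate alkylation (LiN(iPr)2, THF, −78 °C; then F5, −100 → −78 °C) gives the alkylated hydrazone F6; the auxiliary is used as the enantiomer expected to give the R centre by the usual azaenolate model. Two-phase aqueous oxalic acid followed by 1 M HCl/THF removes the auxiliary and the ketal and returns keto-aldehyde 3, which is cyclised to 4 as in step 1.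

## Further compounds

F1 | step 3 | cis-fused trimethylsilyl enol ether of the C8 ketone (C8=C9, C8–OSiMe3, 3-OPMB) | C1C[C@@]2(C)[C@H](CC[C@@H](OCc3ccc(OC)cc3)[C@@H]2C)C=C1O[Si](C)(C)C
F2 | step 3 | (1R,4aR,5R,6R,8aS)-1-hydroxy-6-[(4-methoxybenzyl)oxy]-4a,5-dimethyloctahydronaphthalen-2(1H)-one | C1C[C@@]2(C)[C@H](CC[C@@H](OCc3ccc(OC)cc3)[C@@H]2C)[C@@H](O)C1=O
F3 | step 5 | trimethylsilyl enol ether of 9 (C7=C8, C8–OSiMe3) | C=1C[C@@]2(C)[C@H](CC[C@@H](OCc3ccc(OC)cc3)[C@@H]2C)[C@@H](O[Si](CC)(CC)CC)C=1O[Si](C)(C)C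
F4 | step 1 | (E)-hydrazone of [(4-methoxybenzyl)oxy]acetaldehyde and 1-amino-2-(methoxymethyl)pyrrolidine (hand of the auxiliary not drawn here or in F6) | COCC1CCCN1/N=C/COCc1ccc(OC)cc1
F5 | step 1 | 2-ethyl-2-(2-iodoethyl)-1,3-dioxolane | CCC1(CCI)OCCO1
F6 | step 1 | (E)-hydrazone of (2R)-4-(2-ethyl-1,3-dioxolan-2-yl)-2-[(4-methoxybenzyl)oxy]butanal and 1-amino-2-(methoxymethyl)pyrrolidine | CCC1(CC[C@@H](OCc2ccc(OC)cc2)/C=N/N2CCCC2COC)OCCO1
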